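**Strategy.** Everything rests on disconnecting the O–C2 bond of the 1,4-dioxane ring back to a benzylic C–H bond. C2 lies para to the free phenol of the guaiacyl ring, so DDQ can dearomatise that ring to a p-quinone methide. The 3'-OH of the flavone B ring then adds to it, closing the dioxane ring and setting C2 trans to C3 in the last step, which delivers the unprotected target directly. The precursor is a saturated, fully deprotected seco-flavone whose 4'-oxygen carries an (S)-1-hydroxy-3-(4-hydroxy-3-methoxyphenyl)propan-2-yl group. Its single stereocentre (the future C3) comes from (R)-benzyl glycidyl ether by Mitsunobu inversion.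

Key step: step 7

Remark: compounds 1, 2, 4, 5 and 9 are taken as commercial, and the trans-2,3-disubstituted benzodioxane is taken as the favoured product of the reversible quinone methide closure.

**Step 1**
Reactants: 1 5-hydroxyvanillin (3,4-dihydroxy-5-methoxybenzaldehyde)
Product: 3 3-(benzyloxy)-4-hydroxy-5-methoxybenzaldehyde
Conditions: NaH (2.2 equiv), DMSO, rt; then BnBr (1.0 equiv), rt; aq. HCl work-up
Reagents that add atoms: benzyl bromide (2), BrCc1ccccc1
Why: Williamson etherification of the dianion; the 4-phenoxide is delocalised into the para aldehyde and flanked on both sides, so the more nucleophilic 3-phenoxide should take the single equivalent of benzyl bromide.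

**Step 2**
Reactants: 4 1-(benzyloxy)-4-bromo-2-methoxybenzene; 5 (R)-benzyl glycidyl ether
Product: 7 (2R)-1-(benzyloxy)-3-[4-(benzyloxy)-3-methoxyphenyl]propan-2-ol, via arylmagnesium bromide 6 (not isolated)
Conditions: Mg, cat. I2, THF, 40 °C; then CuI (10 mol %), 5, THF, −30 to 0 °C; aq. NH4Cl
Reagents that add atoms: none
Why: Copper-catalysed Grignard opening of a terminal epoxide at the unsubstituted carbon; the stereocentre of 5 is not touched and is carried over unchanged.

**Step 3**
Reactants: 3 3-(benzyloxy)-4-hydroxy-5-methoxybenzaldehyde; 7 (2R)-1-(benzyloxy)-3-[4-(benzyloxy)-3-methoxyphenyl]propan-2-ol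
Product: 8 3-(benzyloxy)-4-{[(2S)-1-(benzyloxy)-3-[4-(benzyloxy)-3-methoxyphenyl]propan-2-yl]oxy}-5-methoxybenzaldehyde
Conditions: PPh3, DIAD, THF, 0 °C to rt
Reagents that add atoms: none
Why: Mitsunobu etherification; the acidic para-formyl phenol is a good pronucleophile and SN2 displacement at the carbinol carbon inverts (R) to (S), which fixes the future C3.

**Step 4**
Reactants: 8 the aldehyde of step 3; 9 1-[2,4-bis(benzyloxy)-6-hydroxyphenyl]ethanone
Product: 10 (2E)-1-[2,4-bis(benzyloxy)-6-hydroxyphenyl]-3-(3-(benzyloxy)-4-{[(2S)-1-(benzyloxy)-3-[4-(benzyloxy)-3-methoxyphenyl]propan-2-yl]oxy}-5-methoxyphenyl)prop-2-en-1-one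
Conditions: 50% aq. KOH, EtOH/THF, rt
Reagents that add atoms: none
Why: Claisen–Schmidt condensation to the (E)-2'-hydroxychalcone; the ether stereocentre has no acidic hydrogen and should survive the base.

**Step 5**
Reactants: 10 the chalcone of step 4
Product: 11 5,7-bis(benzyloxy)-2-(3-(benzyloxy)-4-{[(2S)-1-(benzyloxy)-3-[4-(benzyloxy)-3-methoxyphenyl]propan-2-yl]oxy}-5-methoxyphenyl)-4H-chromen-4-one
Conditions: I2 (10 mol %), DMSO, 110 °C
Reagents that add atoms: none
Why: Iodine/DMSO oxidative cyclisation of a 2'-hydroxychalcone to the flavone (oxa-Michael closure, then dehydrogenation with DMSO as terminal oxidant); benzyl and alkyl aryl ethers tolerate these conditions.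

**Step 6**
Reactants: 11 the pentabenzyl flavone of step 5
Product: 12 5,7-dihydroxy-2-(3-hydroxy-4-{[(2S)-1-hydroxy-3-(4-hydroxy-3-methoxyphenyl)propan-2-yl]oxy}-5-methoxyphenyl)-4H-chromen-4-one
Conditions: H2 (1 atm), 20% Pd(OH)2/C, THF/MeOH, rt
Reagents that add atoms: none
Why: Hydrogenolysis of the four aryl benzyl ethers and the primary benzyl ether; the non-benzylic 4'-O–CH bond and the chromone double bond should survive under mild pressure and monitored conversion.

**Step 7**
Reactants: 12 the seco-flavone of step 6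
Product: 14 5'-methoxyhydnocarpin, via p-quinone methide 13 (not isolated)
Conditions: DDQ (1.05 equiv), dry 1,4-dioxane (0.01 M), rt, dark
Reagents that add atoms: none
Why: DDQ should abstract hydride from the benzylic CH2 para to the guaiacyl OH, dearomatising that ring to p-quinone methide 13, and the 3'-OH then adds to the exocyclic carbon (oxa-1,6-addition) with rearomatisation. The closest known reaction type is the DDQ oxidative cyclisation of 1-(2-hydroxyphenyl)-3-(4-hydroxyphenyl)propanes to flavans. The dioxane ring closes in a 6-exo-trig mode. C2 is controlled by the existing C3 centre: a chair-like transition state with CH2OH and the quinonoid ring both equatorial leads to the trans (2R,3R) isomer, and reversible reopening through the same quinone methide favours the more stable trans product. Chemoselectivity is needed and rests on the substrate: only the guaiacyl phenol has a para benzylic C–H, the A-ring phenols are deactivated by the chromone carbonyl, and only the 3'-OH can reach the quinone methide in a six-membered closure. One equivalent of oxidant, high dilution and a dry aprotic solvent are used to limit over-oxidation, intermolecular capture and tautomerisation of 13 to the enol ether.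

**Compound list**
1 | 5-hydroxyvanillin | COc1cc(C=O)cc(O)c1O | starting material
2 | benzyl bromide | BrCc1ccccc1 | starting material
3 | 3-(benzyloxy)-4-hydroxy-5-methoxybenzaldehyde | COc1cc(C=O)cc(OCc2ccccc2)c1O | intermediate
4 | 1-(benzyloxy)-4-bromo-2-methoxybenzene | COc1cc(Br)ccc1OCc1ccccc1 | starting material
5 | (R)-benzyl glycidyl ether | C1O[C@H]1COCc1ccccc1 | starting material
6 | [4-(benzyloxy)-3-methoxyphenyl]magnesium bromide | COc1cc([Mg]Br)ccc1OCc1ccccc1 | intermediate
7 | (2R)-1-(benzyloxy)-3-[4-(benzyloxy)-3-methoxyphenyl]propan-2-ol | COc1cc(C[C@@H](O)COCc2ccccc2)ccc1OCc1ccccc1 | intermediate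
8 | 3-(benzyloxy)-4-{[(2S)-1-(benzyloxy)-3-[4-(benzyloxy)-3-methoxyphenyl]propan-2-yl]oxy}-5-methoxybenzaldehyde | COc1cc(C=O)cc(OCc2ccccc2)c1O[C@@H](Cc1ccc(OCc2ccccc2)c(OC)c1)COCc1ccccc1 | intermediate
9 | 1-[2,4-bis(benzyloxy)-6-hydroxyphenyl]ethanone | CC(=O)c1c(O)cc(OCc2ccccc2)cc1OCc1ccccc1 | starting material
10 | (E)-chalcone of 8 and 9 | O=C(/C=C/c1cc(OC)c(O[C@@H](Cc2ccc(OCc3ccccc3)c(OC)c2)COCc2ccccc2)c(OCc2ccccc2)c1)c1c(O)cc(OCc2ccccc2)cc1OCc1ccccc1 | intermediate
11 | pentabenzyl seco-flavone | O=c1cc(-c2cc(OC)c(O[C@@H](Cc3ccc(OCc4ccccc4)c(OC)c3)COCc3ccccc3)c(OCc3ccccc3)c2)oc2cc(OCc3ccccc3)cc(OCc3ccccc3)c12 | intermediate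
12 | 5,7-dihydroxy-2-(3-hydroxy-4-{[(2S)-1-hydroxy-3-(4-hydroxy-3-methoxyphenyl)propan-2-yl]oxy}-5-methoxyphenyl)-4H-chromen-4-one | O=c1cc(-c2cc(OC)c(O[C@@H](Cc3ccc(O)c(OC)c3)CO)c(O)c2)oc2cc(O)cc(O)c12 | intermediate
13 | p-quinone methide of 12 (2-methoxy-4-alkylidenecyclohexa-2,5-dienone, S at the ether carbon) | O=c1cc(-c2cc(OC)c(O[C@@H](C=C3C=CC(=O)C(OC)=C3)CO)c(O)c2)oc2cc(O)cc(O)c12 | intermediate
14 | 5'-methoxyhydnocarpin, (2R,3R) | COc1cc([C@H]2Oc3cc(-c4cc(=O)c5c(O)cc(O)cc5o4)cc(OC)c3O[C@@H]2CO)ccc1O | target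

**Step count and risks**
Total steps: 7. Longest linear sequence: 6 steps (1 → 3 → 8 → 10 → 11 → 12 → 14, or equally from 4).

Steps most likely to fail:

1. Step 7. The oxidation may attack other phenols and give oligomers, the quinone methide may tautomerise to the enol ether with loss of the C3 centre, the product may be oxidised further, or the trans selectivity may be poor. The fallback oxidises on the fully protected compound and closes the ring without an oxidant. It sets out from 11: DDQ (2.5 equiv) in wet CH2Cl2 should oxidise the 3,4-dialkoxybenzylic CH2 to the aryl ketone F1. NaBH4 in THF/MeOH at −20 °C should then give the benzylic alcohol F2 as a mixture of epimers at the carbinol carbon. Hydrogenolysis (H2, Pd(OH)2/C, THF/MeOH) should remove all five benzyl groups to give the hexahydroxy benzylic alcohol F3. Acid (TFA, dry dioxane, rt) should ionise the p-hydroxybenzylic alcohol and close the ring under thermodynamic control, so the mixed carbinol configuration does not matter. The fallback comes back to the route at 14.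

2. Step 3. Etherification of a di-ortho-substituted phenol with a secondary carbinol may be slow, and β-elimination to the propenyl arene may compete. The fallback moves the C–O bond formation to an α-hydroxy ester, where Mitsunobu coupling of hindered phenols is dependable. It sets out from 6 (made from 4) and 3. Grignard 6 with methyl (R)-oxirane-2-carboxylate (C1O[C@H]1C(=O)OC; CuBr·SMe2, THF, −40 °C) should give methyl (2R)-3-[4-(benzyloxy)-3-methoxyphenyl]-2-hydroxypropanoate F4. Mitsunobu coupling with 3 (PPh3, DIAD, THF) should give the (S)-aryloxy ester F5 with inversion. LiBH4 (THF, 0 °C to rt) should reduce ester and aldehyde to the diol F6. MnO2 (CH2Cl2) should reoxidise only the benzylic alcohol to the hydroxy aldehyde F7. Benzylation of the primary alcohol (benzyl 2,2,2-trichloroacetimidate, cat. TfOH, CH2Cl2) comes back to the route at 8.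

3. Step 1. Regioselectivity may be poor, or bis-benzylation may occur. The fallback uses a protect–benzylate–deprotect sequence built on the well-established preference for 4-O-alkylation of the monoanion. It sets out from 1: allyl bromide with Li2CO3 in DMF should give 4-(allyloxy)-3-hydroxy-5-methoxybenzaldehyde F8. BnBr with K2CO3 in DMF should give 4-(allyloxy)-3-(benzyloxy)-5-methoxybenzaldehyde F9. Pd(PPh3)4 (cat.) with morpholine in THF should remove the allyl group and come back to the route at 3.

**Further compounds**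
F1 | step 7 | 5,7-bis(benzyloxy)-2-(3-(benzyloxy)-4-{[(2R)-3-(benzyloxy)-1-[4-(benzyloxy)-3-methoxyphenyl]-1-oxopropan-2-yl]oxy}-5-methoxyphenyl)-4H-chromen-4-one | O=c1cc(-c2cc(OC)c(O[C@@H](C(=O)c3ccc(OCc4ccccc4)c(OC)c3)COCc3ccccc3)c(OCc3ccccc3)c2)oc2cc(OCc3ccccc3)cc(OCc3ccccc3)c12
F2 | step 7 | benzylic alcohol from F1 (epimer mixture at the carbinol carbon, R at the ether carbon) | O=c1cc(-c2cc(OC)c(O[C@@H](C(O)c3ccc(OCc4ccccc4)c(OC)c3)COCc3ccccc3)c(OCc3ccccc3)c2)oc2cc(OCc3ccccc3)cc(OCc3ccccc3)c12
F3 | step 7 | 5,7-dihydroxy-2-(4-{[(2R)-1,3-dihydroxy-1-(4-hydroxy-3-methoxyphenyl)propan-2-yl]oxy}-3-hydroxy-5-methoxyphenyl)-4H-chromen-4-one (epimer mixture at C1 of the chain) | O=c1cc(-c2cc(OC)c(O[C@@H](C(O)c3ccc(O)c(OC)c3)CO)c(O)c2)oc2cc(O)cc(O)c12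
F4 | step 3 | methyl (2R)-3-[4-(benzyloxy)-3-methoxyphenyl]-2-hydroxypropanoate | COc1cc(C[C@@H](O)C(=O)OC)ccc1OCc1ccccc1
F5 | step 3 | methyl (2S)-2-[2-(benzyloxy)-4-formyl-6-methoxyphenoxy]-3-[4-(benzyloxy)-3-methoxyphenyl]propanoate | COc1cc(C=O)cc(OCc2ccccc2)c1O[C@@H](Cc1ccc(OCc2ccccc2)c(OC)c1)C(=O)OC
F6 | step 3 | (2S)-2-[2-(benzyloxy)-4-(hydroxymethyl)-6-methoxyphenoxy]-3-[4-(benzyloxy)-3-methoxyphenyl]propan-1-ol | COc1cc(CO)cc(OCc2ccccc2)c1O[C@@H](Cc1ccc(OCc2ccccc2)c(OC)c1)CO
F7 | step 3 | 3-(benzyloxy)-4-{[(2S)-1-hydroxy-3-[4-(benzyloxy)-3-methoxyphenyl]propan-2-yl]oxy}-5-methoxybenzaldehyde | COc1cc(C=O)cc(OCc2ccccc2)c1O[C@@H](Cc1ccc(OCc2ccccc2)c(OC)c1)CO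
F8 | step 1 | 4-(allyloxy)-3-hydroxy-5-methoxybenzaldehyde | COc1cc(C=O)cc(O)c1OCC=C
F9 | step 1 | 4-(allyloxy)-3-(benzyloxy)-5-methoxybenzaldehyde | COc1cc(C=O)cc(OCc2ccccc2)c1OCC=C
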